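At early times, which concentration sets the order of the second step? I take it to be the coupling partner's: first product meets coupling partner, so with partner in hand the step is pseudo-first-order in first product.

| flask | substrate | coupling partner | remark | time |
|---|---|---|---|---|
| larch | 27 mM | 8 mM | run made earlier |  |
| ash | 27 mM | 36 mM | run made earlier |  |
| north | 27 mM | 13.5 mM |  | 15 min |
| south | 27 mM | 32.4 mM |  | 15 min |
| north-west | 27 mM | 40.5 mM |  | 15 min |

| run | time / min | double product / % | first product / % |
|---|---|---|---|
| larch | 0.667 | 2 | 0 |
| larch | 1.00 | 1 | 0 |
| larch | 1.50 | 0 | 4 |
| larch | 2.50 | 2 | 4 |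
| larch | 5.00 | 0 | 5 |
| larch | 8.00 | 3 | 13 |
| ash | 0.667 | 1 | 3 |
| ash | 1.00 | 2 | 8 |
| ash | 1.50 | 0 | 9 |
| ash | 2.50 | 3 | 12 |
| ash | 5.00 | 3 | 23 |
| ash | 8.00 | 9 | 28 |

(each reading ± 2 percentage points)

* final double product, as a percentage of the substrate charged, for each flask in turn (north, south, north-west)

- the numbers in the tables scatter by 2 percentage points (one standard deviation)
- a reading or a percentage of first product counts all its forms, free or not

What follows for the readings? Write D for double product, M for first product, c̄ for the mean partner concentration over a run and t for the time. Then D/M grows as κ·c̄·t, where κ is the ratio gained per unit of partner exposure c̄·t.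

Which reading gives κ? Larch is poor, with 3% of double product against a scatter of 2 percentage points, so I use ash at 8.00 min, with D at 9% and M at 28%.

And c̄ in ash? Counting the partner held in the two products read, one in each first product and two in each double product, c̄ halfway through that counted use is 29.8 mM. This gives κ = 0.0225 M⁻¹ s⁻¹.

Isn't that one noisy reading? Yes: it carries 2 points on 9%, so κ is a rough reading.

What do you commit to? For north-west, taking c̄ at the same fraction of its charge as in ash, my reckoning gives D/M of 0.678. That is a ratio, not the percentage asked.

The forecast gives 5%, 14% and 18% for north, south and north-west, on this ground: “a second step about as fast as the first, roughly 0.8 times”.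

    substrate + coupling partner → first product (k = 0.0322 M⁻¹ s⁻¹)
    substrate + coupling partner → other mono adduct (k = 0.0298 M⁻¹ s⁻¹)
    coupling partner + first product → double product (k = 0.0163 M⁻¹ s⁻¹)
    coupling partner + other mono adduct → double product (k = 0.0263 M⁻¹ s⁻¹)
    crystals ⇌ first product, rate k5*(cs5 - [first product]) while solid is left; crystals form when [first product] > cs5 (solubility = 2.80 mM, k = 0.181 s⁻¹)

The flasks give 2.26%, 9.90% and 14.1%, within the tolerance of the forecast. North-west also held 25.5% of other mono adduct at 15.0 min. Now κ is used with the simulated figures, taking c̄ as the mean of charge and what was left. In north-west, c̄ of 28.5 mM and first product at 35.4%, crystals counted, give 20.4% of double product against 14.1%. In south, c̄ of 22.2 mM and first product at 31.5% give 14.1% against 9.90%.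

The earlier runs and the new flask are calculated for an exercise, noise included.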